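**Plan**

1. Retrosynthesis: the O1–C2 bond of ring C is cut first (flav-2-ene from an aryl ketone and a ring A phenol), then the C4a–C5 (equivalent to C4a–C8a) bond of ring A, which leads back to a 4-benzyloxy-2-pyrone; the pyrone is then cut to an ester plus acetoacetate, followed by C4–C4a (malonate Michael addition), C3–C4 (aldol condensation) and C4–C8 of ring D (formylation).
2. Forward: benzylated (+)-catechin is formylated at C8 and condensed to a chalcone; malonate addition, dealkoxycarbonylation, ketalisation, acetoacetate acylation, lactonisation and O-benzylation give the pyrone; ring A is grown from the pyrone, ring C is closed by cyclodehydration, and hydrogenation finishes.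
3. Enabling feature: ring A is a phloroglucinol whose C4a lies between two equivalent oxygen-bearing carbons (C5 and C8a), with the third oxygen at C7; a 4-alkoxy-2-pyrone gives this pattern when its 6-methylene (future C4a) closes on the lactone carbonyl.
4. Stereochemistry: C2 and C3 of the lower unit come from (+)-catechin; C4 is set by a catalyst-controlled Michael addition; C2 of the upper unit is set by hydrogenation of the flav-2-ene anti to the C4 aryl group (2,4-cis).

Key step: step 13

Conventions: the upper flavan unit has rings A (phloroglucinol), C (pyran) and B (catechol) and carries the locants C2, C3, C4, C4a and so on; the lower catechin unit has rings D (benzo), F (pyran) and E (catechol). "Cat" is the perbenzylated lower unit bonded through C8 of ring D, (2R,3S)-3,5,7-tris(benzyloxy)-2-[3,4-bis(benzyloxy)phenyl]chroman-8-yl. "ArB" is 3,4-bis(benzyloxy)phenyl (ring B).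

The facial sense of the amine–thiourea with chalcone 9 is not assigned in advance; a trial would show which C4 epimer dominates, and the quinine- or quinidine-derived pseudoenantiomer would be used accordingly, with nothing else changed.

**Route**

Step 1
Reactants: 1 (+)-catechin
Product: 2 5,7,3',4'-tetra-O-benzyl-(+)-catechin
Conditions: BnBr (4.5 equiv), K2CO3 (5 equiv), DMF, 0 °C to rt, Ar
Reagents that add atoms: benzyl bromide, BrCc1ccccc1
Why: Williamson etherification in which K2CO3 ionises only the four phenols, so the C3 alcohol stays free, the mild base avoids C2 epimerisation, and both stereocentres of 1 are carried through.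

Step 2
Reactants: 2 5,7,3',4'-tetra-O-benzyl-(+)-catechin
Product: 3 8-bromo-5,7,3',4'-tetra-O-benzyl-(+)-catechin
Conditions: NBS (1.0 equiv), CH2Cl2, −78 °C to rt
Reagents that add atoms: N-bromosuccinimide, O=C1CCC(=O)N1Br
Why: Electrophilic aromatic bromination of the trioxygenated ring D, which for this tetrabenzyl ether is known to go to C8 with one equivalent of NBS at low temperature.

Step 3
Reactants: 3 8-bromo-5,7,3',4'-tetra-O-benzyl-(+)-catechin
Product: 4 8-bromo-3,5,7,3',4'-penta-O-benzyl-(+)-catechin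
Conditions: NaH (1.5 equiv), BnBr (1.3 equiv), DMF, 0 °C to rt
Reagents that add atoms: benzyl bromide, BrCc1ccccc1
Why: Williamson etherification of the secondary alkoxide; the aryl bromide and the aryl benzyl ethers are inert, and the C3 oxygen must be capped for the organolithium, enolate and Mitsunobu steps ahead.

Step 4
Reactants: 4 8-bromo-3,5,7,3',4'-penta-O-benzyl-(+)-catechin
Product: 6 penta-O-benzylcatechin-8-carbaldehyde, via aryllithium 5 (not isolated)
Conditions: n-BuLi (1.1 equiv), THF, −78 °C; DMF (3 equiv), −78 to 0 °C; aq. NH4Cl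
Reagents that add atoms: N,N-dimethylformamide, CN(C)C=O
Why: Bromine–lithium exchange outruns benzylic deprotonation at −78 °C and the aryllithium is formylated by DMF (Bouveault aldehyde synthesis), which places the future C4 carbon on C8 of ring D without regiochemical doubt.

Step 5
Reactants: 7 3',4'-dihydroxyacetophenone
Product: 8 3',4'-bis(benzyloxy)acetophenone
Conditions: BnBr (2.3 equiv), K2CO3 (3 equiv), DMF, 60 °C
Reagents that add atoms: benzyl bromide, BrCc1ccccc1
Why: Williamson etherification of the two catechol hydroxyls, giving ring B in the protection used throughout.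

Step 6
Reactants: 6 penta-O-benzylcatechin-8-carbaldehyde; 8 3',4'-bis(benzyloxy)acetophenone
Product: 9 (E)-1-ArB-3-Cat-prop-2-en-1-one (chalcone)
Conditions: KOH (aq.), EtOH–THF, rt
Reagents that add atoms: none
Why: Claisen–Schmidt condensation: the aldehyde cannot enolise, and E1cB dehydration of the aldol gives the conjugated E-enone, forming the C3–C4 bond.

Step 7
Reactants: 9 chalcone; 10 dimethyl malonate
Product: 11 dimethyl 2-[(1S)-3-ArB-3-oxo-1-Cat-propyl]propanedioate
Conditions: dimethyl malonate (5 equiv), 1-[3,5-bis(trifluoromethyl)phenyl]-3-(6'-methoxycinchonan-9-yl)thiourea (10–20 mol%; 9-epi-quinine or 9-epi-quinidine pseudoenantiomer, selected for the 1S adduct 11), toluene, rt to 40 °C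
Reagents that add atoms: none
Why: Catalytic asymmetric Michael addition of a malonate to a chalcone with a bifunctional amine–thiourea: the quinuclidine deprotonates the malonate while the thiourea binds the enone carbonyl, so the new C4–C4a bond forms on one face under catalyst control (the remote lower-unit stereocentres should exert little bias), and because the two C4 epimers are diastereomers a minor one can be removed by chromatography.

Step 8
Reactants: 11 dimethyl 2-[(1S)-3-ArB-3-oxo-1-Cat-propyl]propanedioate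
Product: 12 methyl (3S)-5-ArB-5-oxo-3-Cat-pentanoate
Conditions: LiCl (2 equiv), DMSO–H2O, 150 °C
Reagents that add atoms: none
Why: Krapcho dealkoxycarbonylation: chloride demethylates one ester, the carboxylate loses CO2 and water protonates the enolate under near-neutral conditions that should leave the benzyl ethers and the β-stereocentre alone.

Step 9
Reactants: 12 methyl (3S)-5-ArB-5-oxo-3-Cat-pentanoate
Product: 13 methyl (3S)-4-(2-ArB-1,3-dioxolan-2-yl)-3-Cat-butanoate
Conditions: Me3SiOCH2CH2OSiMe3 (3 equiv), Me3SiOTf (0.1 equiv), CH2Cl2, −20 °C to rt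
Reagents that add atoms: 1,2-bis(trimethylsilyloxy)ethane, C[Si](C)(C)OCCO[Si](C)(C)C
Why: Silyl triflate-catalysed ketalisation with the bis-silyl ether of ethylene glycol runs cold and without free protic acid, so the methyl ester is not transesterified and the 2-arylchroman is not ionised; the dioxolane shuts off enolisation and retro-Michael cleavage of the aryl ketone in the basic steps that follow.

Step 10
Reactants: 13 methyl (3S)-4-(2-ArB-1,3-dioxolan-2-yl)-3-Cat-butanoate; 14 methyl acetoacetate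
Product: 16 methyl (7R)-8-(2-ArB-1,3-dioxolan-2-yl)-3,5-dioxo-7-Cat-octanoate, via acetoacetate dianion 15 (not isolated)
Conditions: methyl acetoacetate (3.5 equiv), NaH then n-BuLi (3.5 equiv each), THF, 0 °C; add 13, 0 °C to rt; aq. NH4Cl
Reagents that add atoms: none
Why: Claisen acylation of the γ-carbon of the acetoacetate dianion by the methyl ester, with excess dianion because the 3,5-dioxo ester is deprotonated as it forms; ketal, benzyl ethers and the non-enolisable stereocentre are not touched.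

Step 11
Reactants: 16 methyl (7R)-8-(2-ArB-1,3-dioxolan-2-yl)-3,5-dioxo-7-Cat-octanoate
Product: 17 6-[(2R)-3-(2-ArB-1,3-dioxolan-2-yl)-2-Cat-propyl]-4-hydroxy-2H-pyran-2-one
Conditions: DBU (1.5 equiv), toluene, 90 °C
Reagents that add atoms: none
Why: Base-mediated lactonisation of a 3,5-dioxo ester, the C5 enol oxygen closing on the ester with loss of methanol, which is the standard route from triketide esters to 6-alkyl-4-hydroxy-2-pyrones.

Step 12
Reactants: 17 6-[(2R)-3-(2-ArB-1,3-dioxolan-2-yl)-2-Cat-propyl]-4-hydroxy-2H-pyran-2-one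
Product: 18 4-benzyloxy-6-[(2R)-3-(2-ArB-1,3-dioxolan-2-yl)-2-Cat-propyl]-2H-pyran-2-one
Conditions: BnOH (1.5 equiv), PPh3, DIAD (1.5 equiv each), THF, 0 °C to rt
Reagents that add atoms: benzyl alcohol, OCc1ccccc1
Why: Mitsunobu alkylation of the acidic 4-hydroxy-2-pyrone, which is known to go on the 4-oxygen and avoids the C3 benzylation that benzyl halides and base can give.

Step 13
Reactants: 18 4-benzyloxy-6-[(2R)-3-(2-ArB-1,3-dioxolan-2-yl)-2-Cat-propyl]-2H-pyran-2-one
Product: 20 5-benzyloxy-2-[(1S)-2-(2-ArB-1,3-dioxolan-2-yl)-1-Cat-ethyl]benzene-1,3-diol, via ring-opened benzyl enoate 19 (not isolated)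
Conditions: BnONa (5 equiv, from NaH and BnOH), BnOH, 170 °C, Ar; AcOH quench
Reagents that add atoms: none
Why: Proposed new method: benzyloxide adds to the lactone carbonyl and opens the ring to the benzyl (E)-3-benzyloxy-5-oxo-2-enoate 19, whose enoate geometry, inherited from the ring, holds the ester cis to the ketone arm; equilibrium enolisation of the ketone toward the side-chain methylene (future C4a) is followed by Claisen attack of that carbon on the ester carbonyl (the former lactone carbon, future C5 or C8a), loss of benzyloxide and tautomerisation of the new carbocycle to the resorcinol. The closest known reaction is the sodium alkoxide-induced recyclisation of 4-methoxy-6-methyl-2-pyrone to phloroglucinol monomethyl ether at high temperature; new here is closure through a substituted methylene that carries a bulky branched chain. Ring A closes in a 6-(enolendo)-exo-trig mode. No stereocentre is formed, and the existing one at C4 has no acidifying neighbour and no β-leaving group while the aryl ketone is a dioxolane, so neither enolisation nor retro-Michael cleavage can scramble it. The step needs carbon closure over return to the pyrone, and enolisation toward the methylene instead of the more acidic doubly activated position: relactonisation only regenerates 18, the doubly activated enolate has no productive closure, and irreversible aromatisation to the resorcinolate should pull both equilibria through. Benzyloxide in benzyl alcohol makes exchange at the ester and at the vinylogous ester degenerate, and the 4-benzyl ether keeps the pyrone from resting as an inert 4-olate.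

Step 14
Reactants: 20 5-benzyloxy-2-[(1S)-2-(2-ArB-1,3-dioxolan-2-yl)-1-Cat-ethyl]benzene-1,3-diol
Product: 23 (4S)-7-benzyloxy-2-ArB-4-Cat-4H-chromen-5-ol (flav-2-ene), via keto diphenol 21 (not isolated), via cyclic hemiketal 22 (not isolated)
Conditions: TsOH·H2O (0.1 equiv), acetone–H2O, rt; then toluene, 4 Å molecular sieves, 50 °C, Ar
Reagents that add atoms: none
Why: Acid hydrolysis of the aryl dioxolane, hemiketalisation by either of the two equivalent ortho phenols (6-exo-trig) and dehydration to the aryl-conjugated enol ether, the usual passage from 3-(2-hydroxyaryl)-1,3-diarylpropan-1-ones to 4H-chromenes; the acid is kept catalytic and the temperature low because the diarylmethine C4–C8 bond is acid-labile.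

Step 15
Reactants: 23 (4S)-7-benzyloxy-2-ArB-4-Cat-4H-chromen-5-ol
Product: 24 (2R,3S)-2-(3,4-dihydroxyphenyl)-8-[(2S,4S)-2-(3,4-dihydroxyphenyl)-5,7-dihydroxychroman-4-yl]chromane-3,5,7-triol (target)
Conditions: H2 (1 atm), Pd(OH)2/C, THF–MeOH, rt
Reagents that add atoms: none
Why: Heterogeneous hydrogenation of the trisubstituted enol ether from the face opposite the pseudoaxial C4 aryl group should leave the C2 and C4 aryl groups cis (2S), and the same catalyst hydrogenolyses all eight benzyl ethers while the cyclic benzylic C2–O bonds survive, as they do in benzylated catechins.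

**Compound list**

1 | (+)-catechin, (2R,3S) | O[C@H]1Cc2c(O)cc(O)cc2O[C@@H]1c1ccc(O)c(O)c1 | starting material
2 | 5,7,3',4'-tetra-O-benzyl-(+)-catechin | O[C@H]1Cc2c(OCc3ccccc3)cc(OCc3ccccc3)cc2O[C@@H]1c1ccc(OCc2ccccc2)c(OCc2ccccc2)c1 | intermediate
3 | 8-bromo-5,7,3',4'-tetra-O-benzyl-(+)-catechin | O[C@H]1Cc2c(OCc3ccccc3)cc(OCc3ccccc3)c(Br)c2O[C@@H]1c1ccc(OCc2ccccc2)c(OCc2ccccc2)c1 | intermediate
4 | 8-bromo-3,5,7,3',4'-penta-O-benzyl-(+)-catechin | Brc1c(OCc3ccccc3)cc(OCc3ccccc3)c2c1O[C@H](c1ccc(OCc3ccccc3)c(OCc3ccccc3)c1)[C@@H](OCc1ccccc1)C2 | intermediate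
5 | 8-lithio-3,5,7,3',4'-penta-O-benzyl-(+)-catechin (aryllithium) | [Li]c1c(OCc3ccccc3)cc(OCc3ccccc3)c2c1O[C@H](c1ccc(OCc3ccccc3)c(OCc3ccccc3)c1)[C@@H](OCc1ccccc1)C2 | intermediate
6 | 3,5,7,3',4'-penta-O-benzyl-(+)-catechin-8-carbaldehyde | O=Cc1c(OCc3ccccc3)cc(OCc3ccccc3)c2c1O[C@H](c1ccc(OCc3ccccc3)c(OCc3ccccc3)c1)[C@@H](OCc1ccccc1)C2 | intermediate
7 | 3',4'-dihydroxyacetophenone | CC(=O)c1ccc(O)c(O)c1 | starting material
8 | 3',4'-bis(benzyloxy)acetophenone | CC(=O)c1ccc(OCc2ccccc2)c(OCc2ccccc2)c1 | intermediate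
9 | (E)-1-[3,4-bis(benzyloxy)phenyl]-3-Cat-prop-2-en-1-one (chalcone) | O=C(/C=C/c1c(OCc3ccccc3)cc(OCc3ccccc3)c2c1O[C@H](c1ccc(OCc3ccccc3)c(OCc3ccccc3)c1)[C@@H](OCc1ccccc1)C2)c1ccc(OCc2ccccc2)c(OCc2ccccc2)c1 | intermediate
10 | dimethyl malonate | COC(=O)CC(=O)OC | starting material
11 | dimethyl 2-[(1S)-3-[3,4-bis(benzyloxy)phenyl]-3-oxo-1-Cat-propyl]propanedioate | COC(=O)C(C(=O)OC)[C@@H](c1c(OCc3ccccc3)cc(OCc3ccccc3)c2c1O[C@H](c1ccc(OCc3ccccc3)c(OCc3ccccc3)c1)[C@@H](OCc1ccccc1)C2)CC(=O)c1ccc(OCc2ccccc2)c(OCc2ccccc2)c1 | intermediate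
12 | methyl (3S)-5-[3,4-bis(benzyloxy)phenyl]-5-oxo-3-Cat-pentanoate | COC(=O)C[C@@H](c1c(OCc3ccccc3)cc(OCc3ccccc3)c2c1O[C@H](c1ccc(OCc3ccccc3)c(OCc3ccccc3)c1)[C@@H](OCc1ccccc1)C2)CC(=O)c1ccc(OCc2ccccc2)c(OCc2ccccc2)c1 | intermediate
13 | methyl (3S)-4-{2-[3,4-bis(benzyloxy)phenyl]-1,3-dioxolan-2-yl}-3-Cat-butanoate | COC(=O)C[C@@H](c1c(OCc3ccccc3)cc(OCc3ccccc3)c2c1O[C@H](c1ccc(OCc3ccccc3)c(OCc3ccccc3)c1)[C@@H](OCc1ccccc1)C2)CC1(c2ccc(OCc3ccccc3)c(OCc3ccccc3)c2)OCCO1 | intermediate
14 | methyl acetoacetate | COC(=O)CC(C)=O | starting material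
15 | sodium lithium dianion of methyl acetoacetate | COC(=O)[CH-]C(=O)[CH2-].[Na+].[Li+] | intermediate
16 | methyl (7R)-8-{2-[3,4-bis(benzyloxy)phenyl]-1,3-dioxolan-2-yl}-3,5-dioxo-7-Cat-octanoate | COC(=O)CC(=O)CC(=O)C[C@@H](c1c(OCc3ccccc3)cc(OCc3ccccc3)c2c1O[C@H](c1ccc(OCc3ccccc3)c(OCc3ccccc3)c1)[C@@H](OCc1ccccc1)C2)CC1(c2ccc(OCc3ccccc3)c(OCc3ccccc3)c2)OCCO1 | intermediate
17 | 6-[(2R)-3-{2-[3,4-bis(benzyloxy)phenyl]-1,3-dioxolan-2-yl}-2-Cat-propyl]-4-hydroxy-2H-pyran-2-one | O=c1cc(O)cc(o1)C[C@@H](c1c(OCc3ccccc3)cc(OCc3ccccc3)c2c1O[C@H](c1ccc(OCc3ccccc3)c(OCc3ccccc3)c1)[C@@H](OCc1ccccc1)C2)CC1(c2ccc(OCc3ccccc3)c(OCc3ccccc3)c2)OCCO1 | intermediate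
18 | 4-benzyloxy-6-[(2R)-3-{2-[3,4-bis(benzyloxy)phenyl]-1,3-dioxolan-2-yl}-2-Cat-propyl]-2H-pyran-2-one | O=c1cc(OCc2ccccc2)cc(o1)C[C@@H](c1c(OCc3ccccc3)cc(OCc3ccccc3)c2c1O[C@H](c1ccc(OCc3ccccc3)c(OCc3ccccc3)c1)[C@@H](OCc1ccccc1)C2)CC1(c2ccc(OCc3ccccc3)c(OCc3ccccc3)c2)OCCO1 | intermediate
19 | benzyl (2E,7R)-3-benzyloxy-8-{2-[3,4-bis(benzyloxy)phenyl]-1,3-dioxolan-2-yl}-5-oxo-7-Cat-oct-2-enoate | O=C(OCc1ccccc1)/C=C(/OCc1ccccc1)CC(=O)C[C@@H](c1c(OCc3ccccc3)cc(OCc3ccccc3)c2c1O[C@H](c1ccc(OCc3ccccc3)c(OCc3ccccc3)c1)[C@@H](OCc1ccccc1)C2)CC1(c2ccc(OCc3ccccc3)c(OCc3ccccc3)c2)OCCO1 | intermediate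
20 | 5-benzyloxy-2-[(1S)-2-{2-[3,4-bis(benzyloxy)phenyl]-1,3-dioxolan-2-yl}-1-Cat-ethyl]benzene-1,3-diol | Oc1cc(OCc2ccccc2)cc(O)c1[C@@H](c1c(OCc3ccccc3)cc(OCc3ccccc3)c2c1O[C@H](c1ccc(OCc3ccccc3)c(OCc3ccccc3)c1)[C@@H](OCc1ccccc1)C2)CC1(c2ccc(OCc3ccccc3)c(OCc3ccccc3)c2)OCCO1 | intermediate
21 | (3S)-3-(4-benzyloxy-2,6-dihydroxyphenyl)-1-[3,4-bis(benzyloxy)phenyl]-3-Cat-propan-1-one | Oc1cc(OCc2ccccc2)cc(O)c1[C@@H](c1c(OCc3ccccc3)cc(OCc3ccccc3)c2c1O[C@H](c1ccc(OCc3ccccc3)c(OCc3ccccc3)c1)[C@@H](OCc1ccccc1)C2)CC(=O)c1ccc(OCc2ccccc2)c(OCc2ccccc2)c1 | intermediate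
22 | (4S)-7-benzyloxy-2-[3,4-bis(benzyloxy)phenyl]-4-Cat-chromane-2,5-diol, both C2 epimers | Oc1cc(OCc2ccccc2)cc5c1[C@@H](c1c(OCc3ccccc3)cc(OCc3ccccc3)c2c1O[C@H](c1ccc(OCc3ccccc3)c(OCc3ccccc3)c1)[C@@H](OCc1ccccc1)C2)CC(O)(c1ccc(OCc2ccccc2)c(OCc2ccccc2)c1)O5 | intermediate
23 | (4S)-7-benzyloxy-2-[3,4-bis(benzyloxy)phenyl]-4-Cat-4H-chromen-5-ol | Oc1cc(OCc2ccccc2)cc5c1[C@@H](c1c(OCc3ccccc3)cc(OCc3ccccc3)c2c1O[C@H](c1ccc(OCc3ccccc3)c(OCc3ccccc3)c1)[C@@H](OCc1ccccc1)C2)C=C(c1ccc(OCc2ccccc2)c(OCc2ccccc2)c1)O5 | intermediate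
24 | (2R,3S)-2-(3,4-dihydroxyphenyl)-8-[(2S,4S)-2-(3,4-dihydroxyphenyl)-5,7-dihydroxychroman-4-yl]chromane-3,5,7-triol | Oc1cc(O)c2c(c1)O[C@H](c1ccc(O)c(O)c1)C[C@@H]2c1c(O)cc(O)c2c1O[C@H](c1ccc(O)c(O)c1)[C@@H](O)C2 | target

**Step count**

Total: 15 steps. Longest linear sequence: 14 steps (steps 1–4 and 6–15, from (+)-catechin); step 5 is a one-step side branch.

**Steps most likely to fail**

Step 13. Closure through the hindered, substituted methylene may be too slow at a temperature the substrate tolerates. Benzyloxide could then attack the benzylic carbon of the pyrone ether by SN2 and strand the material as the unreactive pyrone 4-olate, and prolonged heating in alkoxide could erode aryl benzyl ethers. Fallback with known chemistry, setting out from chalcone 9 and returning at target 24: 9 would be condensed with phloroglucinol (benzene-1,3,5-triol, commercial) under acid catalysis (TsOH·H2O, dioxane, 60 °C). Friedel–Crafts conjugate addition of the triol to the protonated enone and cyclodehydration should give (4S)-2-[3,4-bis(benzyloxy)phenyl]-4-Cat-4H-chromene-5,7-diol F1 together with its C4 epimer F2. The two are diastereomers and would be separated by chromatography. Hydrogenation of F1 under the conditions of step 15 then gives 24. This gives up the pyrone and the catalyst control of C4 in exchange for a short, precedented sequence.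

Step 7. The enone carries a donor-rich, di-ortho-substituted β-aryl group, so conjugate addition may stall or reverse, and the catalyst may discriminate the faces poorly. Fallback, setting out from aldehyde 6 and malonate 10 and returning at 11: the polarity of the bond formation is reversed. Knoevenagel condensation of 6 with 10 (piperidine, AcOH, toluene, reflux with water removal) would give dimethyl 2-(Cat-methylidene)propanedioate F3, a much stronger acceptor. The lithium enolate of ketone 8 F4 (from 8 and LiN(iPr)2, THF, −78 °C) would be added to F3 to give 11 and its epimer at the new centre F5 without catalyst control. These are diastereomers and would be separated by chromatography before step 8.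

Step 15. Palladium may move the C2=C3 double bond to C3=C4 before reduction, which would erase the C4 stereocentre, and hydrogen delivery to C2 may not be fully face-selective. Fallback, setting out from flav-2-ene 23 and returning at 24: ionic hydrogenation (Et3SiH, CF3CO2H, CH2Cl2, −40 °C) protonates C3 and reduces the resulting 2-aryl oxocarbenium ion by hydride delivery anti to the C4 substituent. This should give (2S,4S)-7-benzyloxy-2-[3,4-bis(benzyloxy)phenyl]-4-Cat-chroman-5-ol F6 with no alkene left to migrate. Hydrogenolysis of F6 (H2, Pd(OH)2/C, THF–MeOH) then removes only the benzyl ethers and gives 24.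

**Further compounds**

F1 | step 13 | (4S)-2-[3,4-bis(benzyloxy)phenyl]-4-Cat-4H-chromene-5,7-diol | Oc1cc(O)cc5c1[C@@H](c1c(OCc3ccccc3)cc(OCc3ccccc3)c2c1O[C@H](c1ccc(OCc3ccccc3)c(OCc3ccccc3)c1)[C@@H](OCc1ccccc1)C2)C=C(c1ccc(OCc2ccccc2)c(OCc2ccccc2)c1)O5
F2 | step 13 | (4R)-2-[3,4-bis(benzyloxy)phenyl]-4-Cat-4H-chromene-5,7-diol (C4 epimer of F1) | Oc1cc(O)cc5c1[C@H](c1c(OCc3ccccc3)cc(OCc3ccccc3)c2c1O[C@H](c1ccc(OCc3ccccc3)c(OCc3ccccc3)c1)[C@@H](OCc1ccccc1)C2)C=C(c1ccc(OCc2ccccc2)c(OCc2ccccc2)c1)O5
F3 | step 7 | dimethyl 2-(Cat-methylidene)propanedioate | COC(=O)C(C(=O)OC)=Cc1c(OCc3ccccc3)cc(OCc3ccccc3)c2c1O[C@H](c1ccc(OCc3ccccc3)c(OCc3ccccc3)c1)[C@@H](OCc1ccccc1)C2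
F4 | step 7 | lithium enolate of 3',4'-bis(benzyloxy)acetophenone | [Li]OC(=C)c1ccc(OCc2ccccc2)c(OCc2ccccc2)c1
F5 | step 7 | dimethyl 2-[(1R)-3-[3,4-bis(benzyloxy)phenyl]-3-oxo-1-Cat-propyl]propanedioate (epimer of 11) | COC(=O)C(C(=O)OC)[C@H](c1c(OCc3ccccc3)cc(OCc3ccccc3)c2c1O[C@H](c1ccc(OCc3ccccc3)c(OCc3ccccc3)c1)[C@@H](OCc1ccccc1)C2)CC(=O)c1ccc(OCc2ccccc2)c(OCc2ccccc2)c1
F6 | step 15 | (2S,4S)-7-benzyloxy-2-[3,4-bis(benzyloxy)phenyl]-4-Cat-chroman-5-ol | Oc1cc(OCc2ccccc2)cc5c1[C@@H](c1c(OCc3ccccc3)cc(OCc3ccccc3)c2c1O[C@H](c1ccc(OCc3ccccc3)c(OCc3ccccc3)c1)[C@@H](OCc1ccccc1)C2)C[C@@H](c1ccc(OCc2ccccc2)c(OCc2ccccc2)c1)O5
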